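**Retrosynthetic overview**
1. Target 17 is a γ-butyrolactone whose ring carbons C3 and C4 each carry one exocyclic benzylic CH2, trans to each other (3,4-dimethoxybenzyl at C3 next to the C2 carbonyl, 3,4,5-trimethoxybenzyl at C4), while C5 is a bare OCH2. Both exocyclic C–C bonds can therefore be laid across the C3=C4 bond of a butenolide.
2. C5 is traced back to a menthyl acetal carbon (reductive opening, relactonization) and the C4 benzylic CH2 to a 2-aryl-1,3-dithiane carbon (desulfurization), giving adduct 13.
3. Key disconnection of 13: the C4–C(dithiane) and C3–CH2Ar bonds, made in one pot from lithiated dithiane 11, (5R)-menthyloxybutenolide 6 and benzylic bromide 10.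
4. Butenolide 6 comes from furfural 1 by photo-oxygenation and acetalization with (−)-menthol 4; dithiane 8 from aldehyde 7; bromide 10 from alcohol 9.
5. Ring order: the lactone is the only ring to be provided; it arrives preformed from the furan of 1 (step 1), no ring closes in the key step, and it is opened and re-closed once in step 7.

Key step: step 5

Assumption: in step 2 the two C5 acetal epimers interconvert under the acid catalyst, so material held in solution as the 5S epimer can be funnelled into the crystalline 5R epimer.

**Route**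

Step 1
Reactants: 1 furfural
Product: 3 5-hydroxyfuran-2(5H)-one (racemic), via furfural 2,5-endoperoxide 2 (not isolated)
Conditions: O2, hν (visible), methylene blue (cat.), MeOH, 20 °C
Reagents that add atoms: oxygen, O=O
Why: Sensitized singlet-oxygen [4+2] cycloaddition to the furan gives endoperoxide 2, which fragments in methanol with loss of the formyl carbon as methyl formate to the γ-hydroxybutenolide (furan photo-oxygenation); the acetal carbon is racemic here and is fixed in step 2.

Step 2
Reactants: 3 5-hydroxyfuran-2(5H)-one; 4 (−)-menthol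
Product: 6 (5R)-5-[(1R,2S,5R)-menthyloxy]furan-2(5H)-one, via 5S acetal epimer 5 (not isolated)
Conditions: p-TsOH·H2O (cat.), toluene, reflux (Dean–Stark); crystallize from petroleum ether, −20 °C; mother liquor re-equilibrated with the acid and recrystallized
Reagents that add atoms: none
Why: Acid-catalysed acetalization of the pseudo-acid lactol through the ring oxocarbenium ion gives both C5 epimers, of which the 5R epimer crystallizes, and acid epimerization of the acetal carbon converts the dissolved 5S epimer 5 into it (crystallization-induced diastereomer transformation), so C5 is set by the menthol stereocentres.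

Step 3
Reactants: 7 3,4,5-trimethoxybenzaldehyde
Product: 8 2-(3,4,5-trimethoxyphenyl)-1,3-dithiane
Conditions: HS(CH2)3SH, BF3·OEt2 (cat.), CH2Cl2, 0 °C → rt
Reagents that add atoms: propane-1,3-dithiol, SCCCS
Why: Lewis-acid-catalysed dithioacetalization of an aromatic aldehyde is reliable and gives the acyl-anion equivalent needed for the umpolung addition.

Step 4
Reactants: 9 3,4-dimethoxybenzyl alcohol
Product: 10 3,4-dimethoxybenzyl bromide
Conditions: PBr3, Et2O, 0 °C; used directly
Reagents that add atoms: phosphorus tribromide, BrP(Br)Br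
Why: The alcohol is activated as its phosphite ester and displaced by bromide (SN2); the electron-rich benzylic bromide is labile and is therefore made immediately before the key step.

Step 5
Reactants: 8 2-(3,4,5-trimethoxyphenyl)-1,3-dithiane; 6 (5R)-5-[(1R,2S,5R)-menthyloxy]furan-2(5H)-one; 10 3,4-dimethoxybenzyl bromide
Product: 13 (3R,4R,5R)-3-(3,4-dimethoxybenzyl)-5-[(1R,2S,5R)-menthyloxy]-4-[2-(3,4,5-trimethoxyphenyl)-1,3-dithian-2-yl]dihydrofuran-2(3H)-one (all-trans on the lactone ring), via 2-lithio-2-(3,4,5-trimethoxyphenyl)-1,3-dithiane 11 (not isolated), via lithium enolate of the conjugate adduct 12 (not isolated)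
Conditions: n-BuLi, THF, −30 °C; 6, THF, −78 °C; then 10, TMEDA, −78 → 0 °C; aq. NH4Cl
Reagents that add atoms: none
Why: n-BuLi deprotonates 8 at C2 of the dithiane to the sulfur- and aryl-stabilized carbanion 11, which adds in a Michael fashion to C4 of butenolide 6 to give lithium enolate 12; this is then C-alkylated at C3 by bromide 10 in an SN2 reaction, so the C4–C(dithiane) and C3–CH2 bonds form in one pot. The closest known reaction type is the tandem conjugate addition–enolate alkylation of lithiated 2-aryl-1,3-dithianes on 5-alkoxyfuran-2(5H)-ones. No ring is closed, so no mode of closure applies. The C4 stereocentre is set by the C5 menthyloxy group, which shields its own face of the planar butenolide and forces attack anti to it (4,5-trans), and the C3 stereocentre is set by the bulky C4 dithianyl group, which sends the benzylic bromide to the opposite face of the enolate (3,4-trans). The step needs 1,4- over 1,2-addition, which the soft, hindered, charge-delocalized dithianyl anion in THF at −78 °C should secure, and alkylation faster than retro-Michael reaction or proton transfer, which the reactive benzylic bromide activated by TMEDA should secure.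

Step 6
Reactants: 13 the dithianyl lactone acetal of step 5
Product: 14 (3R,4R,5R)-3-(3,4-dimethoxybenzyl)-5-[(1R,2S,5R)-menthyloxy]-4-(3,4,5-trimethoxybenzyl)dihydrofuran-2(3H)-one
Conditions: Raney Ni (W-2), EtOH, reflux
Reagents that add atoms: none
Why: Hydrogen-loaded Raney nickel hydrogenolyses both benzylic C–S bonds (Mozingo-type desulfurization), turning the dithiane carbon into CH2 while the lactone, the acetal, the aryl ethers and the three ring stereocentres should stay untouched under these neutral conditions.

Step 7
Reactants: 14 the dibenzyl lactone acetal of step 6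
Product: 17 (3R,4R)-3-(3,4-dimethoxybenzyl)-4-(3,4,5-trimethoxybenzyl)dihydrofuran-2(3H)-one (target), via potassium aldehyde carboxylate 15 (not isolated), via potassium hydroxy carboxylate 16 (not isolated)
Conditions: NaBH4, KOH, EtOH/H2O, 20 °C; then 2 M HCl to pH 1, 20 °C
Reagents that add atoms: potassium hydroxide, [K+].[OH-] (its oxygen enters the carboxylate of 15 and can remain as the lactone carbonyl oxygen)
Why: Saponification opens the acyloxy acetal, the hemiacetal loses menthol to unveil the C5 aldehyde 15, borohydride reduces it in situ to 16, and acidification closes the γ-lactone onto the same carboxyl carbon (lactonization), so the veratryl group stays α to the carbonyl and C3 and C4 are not touched as long as hydride delivery outruns enolization of the aldehyde.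

**Compound list**
1 | furfural | O=Cc1ccco1 | starting material
2 | furfural 2,5-endoperoxide (2,3,7-trioxabicyclo[2.2.1]hept-5-ene-1-carbaldehyde, racemic) | O=CC12OOC(C=C1)O2 | intermediate
3 | 5-hydroxyfuran-2(5H)-one (racemic) | O=C1C=CC(O)O1 | intermediate
4 | (−)-menthol, (1R,2S,5R)-2-isopropyl-5-methylcyclohexanol | CC(C)[C@@H]1CC[C@@H](C)C[C@H]1O | starting material
5 | (5S)-5-[(1R,2S,5R)-menthyloxy]furan-2(5H)-one | CC(C)[C@@H]1CC[C@@H](C)C[C@H]1O[C@H]1OC(=O)C=C1 | intermediate
6 | (5R)-5-[(1R,2S,5R)-menthyloxy]furan-2(5H)-one | CC(C)[C@@H]1CC[C@@H](C)C[C@H]1O[C@@H]1OC(=O)C=C1 | intermediate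
7 | 3,4,5-trimethoxybenzaldehyde | COc1cc(C=O)cc(OC)c1OC | starting material
8 | 2-(3,4,5-trimethoxyphenyl)-1,3-dithiane | COc1cc(C2SCCCS2)cc(OC)c1OC | intermediate
9 | 3,4-dimethoxybenzyl alcohol | COc1ccc(CO)cc1OC | starting material
10 | 3,4-dimethoxybenzyl bromide | COc1ccc(CBr)cc1OC | intermediate
11 | 2-lithio-2-(3,4,5-trimethoxyphenyl)-1,3-dithiane | COc1cc(C2([Li])SCCCS2)cc(OC)c1OC | intermediate
12 | lithium (4R,5R)-5-[(1R,2S,5R)-menthyloxy]-4-[2-(3,4,5-trimethoxyphenyl)-1,3-dithian-2-yl]-4,5-dihydrofuran-2-olate (4,5-trans lactone enolate) | CC(C)[C@@H]1CC[C@@H](C)C[C@H]1O[C@@H]1OC(O[Li])=C[C@H]1C1(c2cc(OC)c(OC)c(OC)c2)SCCCS1 | intermediate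
13 | (3R,4R,5R)-3-(3,4-dimethoxybenzyl)-5-[(1R,2S,5R)-menthyloxy]-4-[2-(3,4,5-trimethoxyphenyl)-1,3-dithian-2-yl]dihydrofuran-2(3H)-one | CC(C)[C@@H]1CC[C@@H](C)C[C@H]1O[C@@H]1OC(=O)[C@H](Cc2ccc(OC)c(OC)c2)[C@H]1C1(c2cc(OC)c(OC)c(OC)c2)SCCCS1 | intermediate
14 | (3R,4R,5R)-3-(3,4-dimethoxybenzyl)-5-[(1R,2S,5R)-menthyloxy]-4-(3,4,5-trimethoxybenzyl)dihydrofuran-2(3H)-one | CC(C)[C@@H]1CC[C@@H](C)C[C@H]1O[C@@H]1OC(=O)[C@H](Cc2ccc(OC)c(OC)c2)[C@H]1Cc1cc(OC)c(OC)c(OC)c1 | intermediate
15 | potassium (2R,3R)-2-(3,4-dimethoxybenzyl)-4-oxo-3-(3,4,5-trimethoxybenzyl)butanoate | O=C[C@H](Cc1cc(OC)c(OC)c(OC)c1)[C@@H](Cc1ccc(OC)c(OC)c1)C(=O)[O-].[K+] | intermediate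
16 | potassium (2R,3R)-2-(3,4-dimethoxybenzyl)-4-hydroxy-3-(3,4,5-trimethoxybenzyl)butanoate | OC[C@H](Cc1cc(OC)c(OC)c(OC)c1)[C@@H](Cc1ccc(OC)c(OC)c1)C(=O)[O-].[K+] | intermediate
17 | (3R,4R)-3-(3,4-dimethoxybenzyl)-4-(3,4,5-trimethoxybenzyl)dihydrofuran-2(3H)-one | COc1ccc(C[C@H]2C(=O)OC[C@@H]2Cc2cc(OC)c(OC)c(OC)c2)cc1OC | target

**Step count**
Total: 7 steps. Longest linear sequence: 5 steps (steps 1, 2, 5, 6, 7 from furfural); steps 3 and 4 are one-step side branches feeding step 5.

**Steps most likely to fail**

Step 5 (key step). The enolate may be lost before benzylation, by reversal of the conjugate addition on warming or by proton transfer, while the labile bromide decomposes; some attack at the lactone carbonyl is also possible. Fallback: the tandem process is split into two separate operations. Setting out from 8 and 6, anion 11 is added to 6 at −78 °C and the mixture is quenched cold with aq. NH4Cl, so that the conjugate adduct (4R,5R)-5-[(1R,2S,5R)-menthyloxy]-4-[2-(3,4,5-trimethoxyphenyl)-1,3-dithian-2-yl]dihydrofuran-2(3H)-one F1 can be isolated and purified. Its enolate is then generated separately with LiN(SiMe3)2 in THF/DMPU at −78 °C and alkylated with 10, again anti to the C4 dithianyl group, which returns to the route at 13.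

Step 7. Under KOH the open-chain aldehyde may enolize before hydride arrives, which would erode the C4 configuration and lead to the cis lactone; incomplete acetal opening is the other concern. Fallback: the auxiliary is removed under acid instead of base. Setting out from 14, aqueous trifluoroacetic acid at 40 °C should hydrolyse the menthyl acetal to the pseudo-acid lactol (3R,4R)-3-(3,4-dimethoxybenzyl)-5-hydroxy-4-(3,4,5-trimethoxybenzyl)dihydrofuran-2(3H)-one F2 (mixture of C5 epimers). Its masked aldehyde is then reduced with NaBH4 in EtOH at 0 °C without added hydroxide, and acidification with HCl closes the lactone, coming back to the route at 17.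

Step 6. Desulfurization on the nickel surface may stall at the hindered quaternary dithiane carbon flanked by the menthyl acetal, or material may be lost by adsorption or over-reduction. Fallback: the order of the end game is reversed and the sulfur is removed by a homogeneous radical chain. Setting out from 13, the conditions of step 7 (NaBH4, KOH, EtOH/H2O; then HCl) should give the dithianyl lactone (3R,4R)-3-(3,4-dimethoxybenzyl)-4-[2-(3,4,5-trimethoxyphenyl)-1,3-dithian-2-yl]dihydrofuran-2(3H)-one F3. Tributyltin hydride with AIBN in refluxing toluene should then cleave both benzylic C–S bonds (stannane reduction of dithioacetals), coming back to the route at 17.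

**Further compounds**
F1 | step 5 | (4R,5R)-5-[(1R,2S,5R)-menthyloxy]-4-[2-(3,4,5-trimethoxyphenyl)-1,3-dithian-2-yl]dihydrofuran-2(3H)-one | CC(C)[C@@H]1CC[C@@H](C)C[C@H]1O[C@@H]1OC(=O)C[C@H]1C1(c2cc(OC)c(OC)c(OC)c2)SCCCS1
F2 | step 7 | (3R,4R)-3-(3,4-dimethoxybenzyl)-5-hydroxy-4-(3,4,5-trimethoxybenzyl)dihydrofuran-2(3H)-one (C5 epimer mixture) | OC1OC(=O)[C@H](Cc2ccc(OC)c(OC)c2)[C@H]1Cc1cc(OC)c(OC)c(OC)c1
F3 | step 6 | (3R,4R)-3-(3,4-dimethoxybenzyl)-4-[2-(3,4,5-trimethoxyphenyl)-1,3-dithian-2-yl]dihydrofuran-2(3H)-one | COc1ccc(C[C@H]2C(=O)OC[C@@H]2C2(c3cc(OC)c(OC)c(OC)c3)SCCCS2)cc1OC
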